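(The runs were generated by integration from invented constants, and the scatter is random.)

If target is to be the main content of the flask at the end, I charge Thursday's amount of solid reagent, not Wednesday's. The flasks, the runs and the questions are these.

| flask | starting material | solid reagent | remark | time |
|---|---|---|---|---|
| grey | 0.30 M | 0.29 M | run made earlier |  |
| violet | 0.30 M | 0.62 M | run made earlier |  |
| Wednesday's | 0.30 M | 0.240 M |  | 50 h |
| Thursday's | 0.30 M | 0.480 M |  | 50 h |

| run | time / h | starting material / % | target / % |
|---|---|---|---|
| grey | 3.00 | 71 | 29 |
| grey | 4.00 | 67 | 36 |
| grey | 6.00 | 58 | 40 |
| grey | 10.0 | 55 | 47 |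
| grey | 15.0 | 52 | 44 |
| grey | 25.0 | 53 | 52 |
| grey | 40.0 | 54 | 45 |
| violet | 3.00 | 72 | 26 |
| violet | 4.00 | 62 | 35 |
| violet | 6.00 | 48 | 58 |
| violet | 10.0 | 27 | 72 |
| violet | 15.0 | 24 | 76 |
| violet | 25.0 | 23 | 80 |
| violet | 40.0 | 25 | 77 |

(scatter of a reading: 2 percentage points)

- for target the crystals are counted in
- as a solid, counted per litre of solution: crystals, solid reagent
- candidate steps: 2 partner -> side product; solid reagent <-> partner; crystals <-> target; starting material + partner -> target
- at the start none of the solid reagent is in solution

- which of these there is most of at the end, counted by the starting material in it, Wednesday's (target / starting material)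
- which of these there is most of at the end, counted by the starting material in it, Thursday's (target / starting material)
- amount of the one of these that there is most of at the end, in percent of the starting material charged, Wednesday's
- amount of the one of these that there is most of at the end, in percent of the starting material charged, Thursday's

In each run the two columns add up to about the charge, with crystals counted in target, so I follow c(starting material) and take target as the rest. The curves start alike: 71 % and 72 % at 3.00 h give a logarithmic slope of 0.112 h⁻¹. Then each bends into a level from 15.0 h on, with starting material still present, so solid reagent looks like the limiting reagent. The logarithm of the fall counts the partner met over time, so I divide it by the charge. Grey gives 2.19 L mol⁻¹, violet 2.30 L mol⁻¹, and I carry their mean 2.25 L mol⁻¹: the reach, the fall in ln c(starting material) bought by each mole of solid reagent per litre.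

So I put Wednesday's knee near 4.82 h, reckoned at that early slope, and its level at 58.3 %, above the crossing with target. Thursday's curve I take along violet's early readings, which pass equal amounts between 4.00 h and 6.00 h, and I put its level at 34.0 %, which leaves 66.0 % target. Equal amounts need 0.308 M of solid reagent.

The forecast gives starting material at 60 % for Wednesday's and target at 65 % for Thursday's, on the ground that “the solid seems to hold the partner at a saturated level until it runs out, then conversion stops”.

Wednesday's flask ends with starting material at 57.6 %. Thursday's flask ends with target at 67.5 %.

    2 partner → side product (k = 3.50 L mol⁻¹ h⁻¹)
    solid reagent ⇌ partner, rate k2*(cs2 - [partner]) while solid is left; crystals form when [partner] > cs2 (solubility = 0.280 M, k = 0.400 h⁻¹)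
    crystals ⇌ target, rate k3*(cs3 - [target]) while solid is left; crystals form when [target] > cs3 (solubility = 0.150 M, k = 2.50 h⁻¹)
    starting material + partner → target (k = 1.80 L mol⁻¹ h⁻¹)

In Wednesday's flask half of the turnover of starting material with partner is done by 2.28 h, far shorter than 50 h. Solid reagent stands at 0 % of its charge at 50.0 h, and target is still 42.4 % at 500 h. Starting material and target hold equal amounts at 0.303 M of solid reagent, with Wednesday's 0.240 M below that and Thursday's 0.480 M above it. For Wednesday's flask with 0.60 M of solid reagent the reach gives 74.1 % target, and that flask ends at 76.3 %.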